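**Strategy.** Everything rests on reading ring B of the lactone-half decalin, together with C4, its methyls C18/C19 and the angular methyl C20, as a hidden pinane: a bond from C4 to C7 would close a cyclobutane (C4–C5–C6–C7) and give the skeleton of (+)-verbenone. The key step runs this in reverse. Its precursor is a 4-allyl norpinan-2-one that already carries C20 and the C11–C12 arm; SnCl4 cleaves the strained C7–C4 bond and the tertiary C4 cation is caught by the allyl terminus C3, so ring A (C1–C2–C3–C4–C5–C10) closes on a preformed, stereodefined ring B. The resulting aldehyde supplies both halves; the lactone ring is purchased.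

Key step: step 3

Remarks: positions are named with labdane numbers (C1–C20), also in the bicyclic precursors. Assumption: (1R,5R)-(+)-verbenone and (R)-3-hydroxy-γ-butyrolactone are purchasable. Aldehyde 8 is divided between the two halves, so step 3 is the only ring-forming step of the route.

Step 1
Reactants: 1 (1R,5R)-(+)-verbenone
Product: 2 (1R,4R,5R)-4-allyl-4,6,6-trimethylbicyclo[3.1.1]heptan-2-one
Conditions: allylSiMe3, TiCl4, CH2Cl2, −78 °C; H2O
Reagents that add atoms: allyltrimethylsilane C=CC[Si](C)(C)C
Why: Hosomi–Sakurai conjugate allylation of the β,β-disubstituted enone; the allyl group should enter from the methylene-bridge face, opposite the gem-dimethyl bridge, which sets the future C10 with its methyl cis and the allyl arm trans to the C4 branch on C5.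

Step 2
Reactants: 2 (1R,4R,5R)-4-allyl-4,6,6-trimethylbicyclo[3.1.1]heptan-2-one
Product: 3 methyl 2-[(1R,4S,5S)-4-allyl-4,6,6-trimethyl-2-oxobicyclo[3.1.1]heptan-3-yl]acetate (C3 epimers)
Conditions: LiN(iPr)2, THF, −78 °C; BrCH2CO2Me, DMPU, −78 to 0 °C
Reagents that add atoms: methyl bromoacetate COC(=O)CBr
Why: Enolate alkylation; the bridgehead C–H cannot enolise, so only the enolate toward the future C9 can form, and the new centre is α to the ketone and is corrected in step 4.

Step 3
Reactants: 3 methyl 2-[(1R,4S,5S)-4-allyl-4,6,6-trimethyl-2-oxobicyclo[3.1.1]heptan-3-yl]acetate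
Product: 4 methyl 2-[(4aS,8aS)-7-chloro-5,5,8a-trimethyl-2-oxodecahydronaphthalen-1-yl]acetate (epimers at C9 and at the chloride carbon C2)
Conditions: SnCl4 (2 equiv), CH2Cl2, −78 °C to rt; H2O
Reagents that add atoms: tin tetrachloride Cl[Sn](Cl)(Cl)Cl
Why: Proposed new method: SnCl4 binds the ketone and the strained cyclobutane bond between the α-bridgehead carbon (future C7) and the gem-dimethyl carbon (future C4) heterolyses in a Grob/retro-Prins sense to a tin enolate and a tertiary C4 cation, which the terminal allyl carbon C3 captures; chloride then quenches the secondary C2 cation and water protonates the enolate at C7. The closest known chemistry is the Lewis-acid opening of 4-aryl-6,6-dimethylnorpinan-2-ones, where a phenol oxygen captures the same cation, combined with an ordinary chloride-terminated cation–olefin cyclization; capture by a tethered alkene is the untested element. Ring A closes in a 6-endo-trig cationic mode through a chair in which the C4 branch and the allyl arm are both equatorial on ring B. No stereocentre of the target is created: C5 comes from verbenone and C10 from step 1, so the trans ring fusion is predetermined, while the C2 chloride and C9 are dealt with in step 4. The step needs (a) cleavage of the C7–C4 bond only, secured because it alone gives both an enolate and a tertiary cation, (b) endo attack, secured by the Markovnikov preference for a secondary over a primary cation, and (c) chloride capture faster than hydride or methyl shifts, favoured by low temperature and the chlorostannate counter-ion.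

Step 4
Reactants: 4 methyl 2-[(4aS,8aS)-7-chloro-5,5,8a-trimethyl-2-oxodecahydronaphthalen-1-yl]acetate
Product: 6 methyl 2-[(1R,4aS,8aS)-5,5,8a-trimethyl-2-oxodecahydronaphthalen-1-yl]acetate, via C9-epimeric keto ester 5 (not isolated)
Conditions: Bu3SnH, AIBN (cat.), PhMe, 100 °C; then K2CO3 (cat.), MeOH, rt
Reagents that add atoms: none
Why: Radical-chain hydrodechlorination leaves ketone and ester untouched, and mild base then equilibrates the ketone α-centre C9 toward the equatorial side chain (9α-H), which is also the isomer formed by axial protonation of the enolate anti to the angular methyl.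

Step 5
Reactants: 6 methyl 2-[(1R,4aS,8aS)-5,5,8a-trimethyl-2-oxodecahydronaphthalen-1-yl]acetate
Product: 7 methyl 2-[(1S,4aS,8aS)-5,5,8a-trimethyl-2-methylidenedecahydronaphthalen-1-yl]acetate
Conditions: Ph3PCH3Br, KOtBu, PhMe, 80 °C
Reagents that add atoms: methyltriphenylphosphonium bromide C[P+](c1ccccc1)(c1ccccc1)c1ccccc1.[Br-]
Why: Wittig methylenation of the C8 ketone with a non-stabilised ylide that tolerates the methyl ester; C9 is already in its stable configuration.

Step 6
Reactants: 7 methyl 2-[(1S,4aS,8aS)-5,5,8a-trimethyl-2-methylidenedecahydronaphthalen-1-yl]acetate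
Product: 8 2-[(1S,4aS,8aS)-5,5,8a-trimethyl-2-methylidenedecahydronaphthalen-1-yl]acetaldehyde
Conditions: iBu2AlH (1.1 equiv), CH2Cl2, −78 °C; aqueous work-up
Reagents that add atoms: none
Why: Partial ester reduction at −78 °C stops at the tetrahedral aluminium hemiacetal, which gives the aldehyde on work-up; the isolated alkene is inert.

Step 7
Reactants: 9 (R)-3-hydroxy-γ-butyrolactone
Product: 10 (4R)-4-(tert-butyldimethylsilyloxy)oxolan-2-one
Conditions: TBSCl, imidazole, CH2Cl2, rt
Reagents that add atoms: tert-butyldimethylsilyl chloride CC(C)(C)[Si](C)(C)Cl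
Why: Standard silylation of the secondary alcohol; the stereocentre (future C14, R) is not touched.

Step 8
Reactants: 10 (4R)-4-(tert-butyldimethylsilyloxy)oxolan-2-one; 8 2-[(1S,4aS,8aS)-5,5,8a-trimethyl-2-methylidenedecahydronaphthalen-1-yl]acetaldehyde
Product: 13 (3E,4R)-4-(tert-butyldimethylsilyloxy)-3-{2-[(1S,4aS,8aS)-5,5,8a-trimethyl-2-methylidenedecahydronaphthalen-1-yl]ethylidene}oxolan-2-one, via aldol adduct 11 (not isolated), via mesylate 12 (not isolated)
Conditions: 10, LiN(SiMe3)2, THF, −78 °C; 8; MsCl, −78 to 0 °C; DBU, 0 °C to rt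
Reagents that add atoms: none
Why: Lithium-enolate aldol addition at −78 °C (β-silyloxy γ-lactone enolates survive at this temperature, as in 2-deoxyribonolactone chemistry), mesylation of the aldolate and E1cB elimination, in which mesylate leaves far faster than silyloxide, should give the α-alkylidene lactone as the thermodynamic E isomer (C11 anti to the carbonyl) with C14 uninvolved.

Step 9
Reactants: 13 (3E,4R)-4-(tert-butyldimethylsilyloxy)-3-{2-[(1S,4aS,8aS)-5,5,8a-trimethyl-2-methylidenedecahydronaphthalen-1-yl]ethylidene}oxolan-2-one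
Product: 14 (3E,4R)-4-hydroxy-3-{2-[(1S,4aS,8aS)-5,5,8a-trimethyl-2-methylidenedecahydronaphthalen-1-yl]ethylidene}oxolan-2-one
Conditions: HF·pyridine, THF, 0 °C to rt
Reagents that add atoms: none
Why: Fluoride-mediated desilylation under buffered acidic conditions frees the allylic C14 alcohol without base, which could trigger elimination.

Step 10
Reactants: 15 triethyl phosphonoacetate; 16 2-bromo-1,1-diethoxyethane
Product: 17 ethyl 2-(diethoxyphosphoryl)-4,4-diethoxybutanoate (racemic)
Conditions: NaH, DMF, 0 °C; 16, NaI (cat.), 80 °C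
Reagents that add atoms: none
Why: SN2 C-alkylation of the sodium phosphonoacetate anion under iodide catalysis gives the Horner–Wadsworth–Emmons reagent that carries C13–C16 with the C15 aldehyde masked.

Step 11
Reactants: 17 ethyl 2-(diethoxyphosphoryl)-4,4-diethoxybutanoate; 8 2-[(1S,4aS,8aS)-5,5,8a-trimethyl-2-methylidenedecahydronaphthalen-1-yl]acetaldehyde
Product: 18 ethyl (2E)-4,4-diethoxy-2-{2-[(1S,4aS,8aS)-5,5,8a-trimethyl-2-methylidenedecahydronaphthalen-1-yl]ethylidene}butanoate
Conditions: NaH, THF, 0 °C; 8, 0 °C to rt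
Reagents that add atoms: none
Why: Horner–Wadsworth–Emmons olefination; α-substituted phosphonoacetates and unbranched aliphatic aldehydes should give mainly the E trisubstituted enoate (ester anti to C11).

Step 12
Reactants: 18 ethyl (2E)-4,4-diethoxy-2-{2-[(1S,4aS,8aS)-5,5,8a-trimethyl-2-methylidenedecahydronaphthalen-1-yl]ethylidene}butanoate
Product: 19 (2E)-4,4-diethoxy-2-{2-[(1S,4aS,8aS)-5,5,8a-trimethyl-2-methylidenedecahydronaphthalen-1-yl]ethylidene}butanoic acid
Conditions: LiOH, THF/H2O, 45 °C; 1 M HCl to pH 4, 0 °C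
Reagents that add atoms: lithium hydroxide [Li+].[OH-]
Why: Saponification of the conjugated ethyl ester; the acetal survives base and brief mild acidification and keeps the acid from closing to a lactol.

Step 13
Reactants: 19 (2E)-4,4-diethoxy-2-{2-[(1S,4aS,8aS)-5,5,8a-trimethyl-2-methylidenedecahydronaphthalen-1-yl]ethylidene}butanoic acid; 14 (3E,4R)-4-hydroxy-3-{2-[(1S,4aS,8aS)-5,5,8a-trimethyl-2-methylidenedecahydronaphthalen-1-yl]ethylidene}oxolan-2-one
Product: 21 C15 diethyl acetal of the target (ester of acid 19 at the C14 oxygen of 14), via mixed anhydride 20 (not isolated)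
Conditions: 2,4,6-Cl3C6H2COCl, Et3N, PhMe, rt; 14, DMAP, rt
Reagents that add atoms: none
Why: Yamaguchi esterification; the mixed anhydride of the α-branched acrylic acid acylates the hindered secondary allylic alcohol under DMAP catalysis with retention at C14, and the short exposure to amine limits loss of the new allylic acyloxy group.

Step 14
Reactants: 21 C15 diethyl acetal of the target
Product: 22 target CNP0274315.1
Conditions: AcOH/THF/H2O (3:1:1), 35 °C
Reagents that add atoms: water O
Why: Mild acetal hydrolysis releases the C15 aldehyde; the exocyclic alkenes, the allylic ester and the lactone should tolerate dilute acetic acid.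

**Compound list**

1 | (1R,5R)-(+)-verbenone | CC1=CC(=O)[C@@H]2C[C@H]1C2(C)C | starting material
2 | (1R,4R,5R)-4-allyl-4,6,6-trimethylbicyclo[3.1.1]heptan-2-one (allyl anti to the gem-dimethyl bridge) | C=CC[C@]1(C)CC(=O)[C@@H]2C[C@H]1C2(C)C | intermediate
3 | methyl 2-[(1R,4S,5S)-4-allyl-4,6,6-trimethyl-2-oxobicyclo[3.1.1]heptan-3-yl]acetate, C3 left open | C=CC[C@]1(C)C(CC(=O)OC)C(=O)[C@@H]2C[C@H]1C2(C)C | intermediate
4 | methyl 2-[(4aS,8aS)-7-chloro-5,5,8a-trimethyl-2-oxodecahydronaphthalen-1-yl]acetate, C9 and the chloride carbon left open | COC(=O)CC1C(=O)CC[C@H]2C(C)(C)CC(Cl)C[C@]12C | intermediate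
5 | methyl 2-[(4aS,8aS)-5,5,8a-trimethyl-2-oxodecahydronaphthalen-1-yl]acetate, C9 epimer mixture | COC(=O)CC1C(=O)CC[C@H]2C(C)(C)CCC[C@]12C | intermediate (not isolated)
6 | methyl 2-[(1R,4aS,8aS)-5,5,8a-trimethyl-2-oxodecahydronaphthalen-1-yl]acetate | COC(=O)C[C@H]1C(=O)CC[C@H]2C(C)(C)CCC[C@]12C | intermediate
7 | methyl 2-[(1S,4aS,8aS)-5,5,8a-trimethyl-2-methylidenedecahydronaphthalen-1-yl]acetate | COC(=O)C[C@H]1C(=C)CC[C@H]2C(C)(C)CCC[C@]12C | intermediate
8 | 2-[(1S,4aS,8aS)-5,5,8a-trimethyl-2-methylidenedecahydronaphthalen-1-yl]acetaldehyde | O=CC[C@H]1C(=C)CC[C@H]2C(C)(C)CCC[C@]12C | intermediate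
9 | (R)-3-hydroxy-γ-butyrolactone, (4R)-4-hydroxyoxolan-2-one | O[C@H]1COC(=O)C1 | starting material
10 | (4R)-4-(tert-butyldimethylsilyloxy)oxolan-2-one | CC(C)(C)[Si](C)(C)O[C@H]1COC(=O)C1 | intermediate
11 | (4R)-4-(tert-butyldimethylsilyloxy)-3-{1-hydroxy-2-[(1S,4aS,8aS)-5,5,8a-trimethyl-2-methylidenedecahydronaphthalen-1-yl]ethyl}oxolan-2-one, carbinol and C3 centres left open | CC(C)(C)[Si](C)(C)O[C@H]1COC(=O)C1C(O)C[C@H]1C(=C)CC[C@H]2C(C)(C)CCC[C@]12C | intermediate (not isolated)
12 | methanesulfonate of 11 | CC(C)(C)[Si](C)(C)O[C@H]1COC(=O)C1C(OS(C)(=O)=O)C[C@H]1C(=C)CC[C@H]2C(C)(C)CCC[C@]12C | intermediate (not isolated)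
13 | (3E,4R)-4-(tert-butyldimethylsilyloxy)-3-{2-[(1S,4aS,8aS)-5,5,8a-trimethyl-2-methylidenedecahydronaphthalen-1-yl]ethylidene}oxolan-2-one | CC(C)(C)[Si](C)(C)O[C@H]1COC(=O)/C1=C/C[C@H]1C(=C)CC[C@H]2C(C)(C)CCC[C@]12C | intermediate
14 | (3E,4R)-4-hydroxy-3-{2-[(1S,4aS,8aS)-5,5,8a-trimethyl-2-methylidenedecahydronaphthalen-1-yl]ethylidene}oxolan-2-one | O[C@H]1COC(=O)/C1=C/C[C@H]1C(=C)CC[C@H]2C(C)(C)CCC[C@]12C | intermediate
15 | triethyl phosphonoacetate | CCOC(=O)CP(=O)(OCC)OCC | starting material
16 | 2-bromo-1,1-diethoxyethane | CCOC(CBr)OCC | starting material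
17 | ethyl 2-(diethoxyphosphoryl)-4,4-diethoxybutanoate (racemic) | CCOC(=O)C(CC(OCC)OCC)P(=O)(OCC)OCC | intermediate
18 | ethyl (2E)-4,4-diethoxy-2-{2-[(1S,4aS,8aS)-5,5,8a-trimethyl-2-methylidenedecahydronaphthalen-1-yl]ethylidene}butanoate | CCOC(=O)/C(CC(OCC)OCC)=C/C[C@H]1C(=C)CC[C@H]2C(C)(C)CCC[C@]12C | intermediate
19 | (2E)-4,4-diethoxy-2-{2-[(1S,4aS,8aS)-5,5,8a-trimethyl-2-methylidenedecahydronaphthalen-1-yl]ethylidene}butanoic acid | OC(=O)/C(CC(OCC)OCC)=C/C[C@H]1C(=C)CC[C@H]2C(C)(C)CCC[C@]12C | intermediate
20 | mixed anhydride of 19 with 2,4,6-trichlorobenzoic acid | O=C(OC(=O)/C(CC(OCC)OCC)=C/C[C@H]1C(=C)CC[C@H]2C(C)(C)CCC[C@]12C)c1c(Cl)cc(Cl)cc1Cl | intermediate (not isolated)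
21 | C15 diethyl acetal of the target | C=C1CC[C@H]2C(C)(C)CCC[C@]2(C)[C@H]1C/C=C(\CC(OCC)OCC)C(=O)O[C@H]1COC(=O)/C1=C/C[C@H]1C(=C)CC[C@H]2C(C)(C)CCC[C@]12C | intermediate
22 | CNP0274315.1 | C=C1CC[C@H]2C(C)(C)CCC[C@]2(C)[C@H]1C/C=C(\CC=O)C(=O)O[C@H]1COC(=O)/C1=C/C[C@H]1C(=C)CC[C@H]2C(C)(C)CCC[C@]12C | target

Total step count: 14. Longest linear sequence: 10 steps (1–6, 8, 9, 13, 14).

**Steps most likely to fail**

Step 3 (Proposed new method). The secondary C2 cation may undergo hydride or methyl shifts or lose a proton instead of taking up chloride, ionisation may stop at the ring-opened stage, or the activated ketone may react with the allyl group in a Prins sense. The fallback sets out from 3, comes back at 6, and never passes through a cation at C2. Hydroboration–oxidation of the allyl group (9-BBN; NaBO3) would give the primary alcohol F1, and I2/PPh3/imidazole the iodide F2. The cyclobutane opening long used for nopinone-type ketones (BF3·OEt2, Zn(OAc)2, Ac2O) should then give the ring-opened isopropenyl enol acetate F3, since no π-nucleophile is left on the arm. Ring A would be closed by metal-hydride hydrogen-atom-transfer/nickel hydroalkylation of the isopropenyl group with the tethered primary iodide (Mn(dpm)3, Ni(acac)2, PhSiH3, K2CO3), forming the C3–C4 bond and the gem-dimethyl carbon directly as the decalin enol acetate F4. K2CO3/MeOH would cleave the enol acetate and equilibrate C9 to give 6.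

Step 8. The silyloxide may be eliminated from the lactone enolate before it adds to the aldehyde, the aldolate may revert on warming, or the alkene geometry may be poorly controlled. The fallback sets out from 9 and 8 and comes back at 11. The dianion of unprotected 9 (2 equiv LiN(iPr)2, THF, −78 °C), whose alkoxide cannot act as a leaving group, would be added to 8 to give the diol F5. Selective silylation of the less hindered ring hydroxyl (TBSCl, imidazole) would give 11, which is mesylated and eliminated with DBU to 13 as before.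

Step 13. Acylation by the hindered anhydride may be slow, so that prolonged amine exposure removes the new allylic acyloxy group through deprotonation at C11 or isomerises the enoate. The fallback sets out from 17, uses 14 and 8, and comes back at 21; it moves the esterification to an unhindered acid and builds the hindered enoate afterwards. Saponification of 17 (LiOH) would give the phosphono acid F6. Carbodiimide coupling with 14 (DCC, DMAP cat., 0 °C) would give the phosphonoacetate ester F7. A Masamune–Roush Horner–Wadsworth–Emmons reaction with 8 (LiCl, iPr2NEt, MeCN), whose base is too weak to deprotonate C11, would give 21.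

**Further compounds**

F1 | step 3 | methyl 2-[4-(3-hydroxypropyl)-4,6,6-trimethyl-2-oxobicyclo[3.1.1]heptan-3-yl]acetate (configuration as in 3) | OCCC[C@]1(C)C(CC(=O)OC)C(=O)[C@@H]2C[C@H]1C2(C)C
F2 | step 3 | methyl 2-[4-(3-iodopropyl)-4,6,6-trimethyl-2-oxobicyclo[3.1.1]heptan-3-yl]acetate (configuration as in 3) | ICCC[C@]1(C)C(CC(=O)OC)C(=O)[C@@H]2C[C@H]1C2(C)C
F3 | step 3 | methyl 2-[2-acetoxy-6-(3-iodopropyl)-6-methyl-5-(prop-1-en-2-yl)cyclohex-2-en-1-yl]acetate (isopropenyl and iodopropyl trans) | CC(=O)OC1=CC[C@@H](C(C)=C)[C@](C)(CCCI)C1CC(=O)OC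
F4 | step 3 | methyl 2-[(4aS,8aS)-2-acetoxy-5,5,8a-trimethyl-1,4,4a,5,6,7,8,8a-octahydronaphthalen-1-yl]acetate | CC(=O)OC1=CC[C@H]2C(C)(C)CCC[C@]2(C)C1CC(=O)OC
F5 | step 8 | (4R)-4-hydroxy-3-{1-hydroxy-2-[(1S,4aS,8aS)-5,5,8a-trimethyl-2-methylidenedecahydronaphthalen-1-yl]ethyl}oxolan-2-one | O[C@H]1COC(=O)C1C(O)C[C@H]1C(=C)CC[C@H]2C(C)(C)CCC[C@]12C
F6 | step 13 | 2-(diethoxyphosphoryl)-4,4-diethoxybutanoic acid | CCOC(CC(C(=O)O)P(=O)(OCC)OCC)OCC
F7 | step 13 | 2-(diethoxyphosphoryl)-4,4-diethoxybutanoate ester of 14 at its C14 oxygen | CCOC(CC(C(=O)O[C@H]1COC(=O)/C1=C/C[C@H]1C(=C)CC[C@H]2C(C)(C)CCC[C@]12C)P(=O)(OCC)OCC)OCC
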